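**Retrosynthetic overview**

1. Locants: C1 and C6 are the bridgeheads; C2(=CH2)–C3H2–C4(OAc)–C5(side chain, side-chain CH = C11) is the four-carbon bridge, C7(CHO carbon = C12)=C8–C9 the three-carbon bridge, C10(OAc) the one-carbon bridge. The strategy rests on C3 in the seven-membered ring C1–C2–C3–C4–C5–C6–C10: a lone CH2 between the alkene carbon C2 and the oxygen-bearing C4, that is, the α-carbon of a C4 ketone bonded to a vinyl carbon. C2–C3 is therefore cut to a methyl ketone enolate and a 1-iodovinyl group on C1 of ring A (cyclohexene C1–C9–C8=C7–C6–C10).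
2. C5–C6 of that precursor comes from an Ireland–Claisen rearrangement of the (S)-citronellate of an all-cis cyclohexenol (C8–O, C10–OTBS, C1–iodovinyl); the acid is then taken to the methyl ketone.
3. The cyclohexenol comes from a quinone monoketal: an asymmetric conjugate addition sets C1, iododesilylation gives the vinyl iodide, and two hydride reductions relay C1 to C8 and to C10.
4. Ring order: ring A is carried over from the aromatic starting material; the seven-membered ring is closed last, in step 15; C4 reduction, acetylation, desilylation, allylic oxidation and acetylation finish the route.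

Key step: step 15

Remark: TBS = tert-butyl(dimethyl)silyl; the locants C1–C12 defined above are used for all intermediates; (S)-citronellic acid 11 is taken as a commercial chemical (it is also the chlorite oxidation product of (S)-citronellal).

**Route**

Step 1
Reactants: 1 2-hydroxy-5-methoxybenzaldehyde
Product: 2 2-(hydroxymethyl)-4-methoxyphenol
Conditions: NaBH4, MeOH, 0 °C
Reagents that add atoms: none
Why: Borohydride reduction of the aryl aldehyde gives the benzylic alcohol whose carbon becomes C12.

Step 2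
Reactants: 2 2-(hydroxymethyl)-4-methoxyphenol
Product: 3 2-(TBS-oxymethyl)-4-methoxyphenol
Conditions: t-BuMe2SiCl (1.05 equiv), imidazole, CH2Cl2, 0 °C
Reagents that add atoms: tert-butyl(chloro)dimethylsilane, CC(C)(C)[Si](C)(C)Cl
Why: Silyl ether formation is faster at the primary benzylic hydroxyl than at the hydrogen-bonded phenol, so one equivalent of silyl chloride should give the mono-ether.

Step 3
Reactants: 3 2-(TBS-oxymethyl)-4-methoxyphenol
Product: 4 2-(TBS-oxymethyl)-4,4-dimethoxycyclohexa-2,5-dien-1-one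
Conditions: PhI(OAc)2, MeOH, 0 °C
Reagents that add atoms: methanol, CO
Why: Oxidative dearomatisation of the para-methoxyphenol with capture of methanol at the methoxy-bearing carbon gives the quinone monoketal, in which C10 is masked at the ketone level and both enone units of ring A are present.

Step 4
Reactants: 5 (1-bromoethenyl)trimethylsilane
Product: 7 4,4,5,5-tetramethyl-2-[1-(trimethylsilyl)ethenyl]-1,3,2-dioxaborolane, via alkenylmagnesium bromide 6 (not isolated)
Conditions: Mg, THF, rt; then 2-isopropoxy-4,4,5,5-tetramethyl-1,3,2-dioxaborolane, −78 °C → rt; aq. NH4Cl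
Reagents that add atoms: magnesium, [Mg] (in 6); 2-isopropoxy-4,4,5,5-tetramethyl-1,3,2-dioxaborolane, CC(C)OB1OC(C)(C)C(C)(C)O1
Why: Grignard formation from the vinyl bromide followed by borylation with the isopropoxy boronate is the standard access to alkenyl pinacol boronates.

Step 5
Reactants: 4 2-(TBS-oxymethyl)-4,4-dimethoxycyclohexa-2,5-dien-1-one; 7 4,4,5,5-tetramethyl-2-[1-(trimethylsilyl)ethenyl]-1,3,2-dioxaborolane
Product: 8 (5S)-4,4-dimethoxy-2-(TBS-oxymethyl)-5-[1-(trimethylsilyl)ethenyl]cyclohex-2-en-1-one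
Conditions: [Rh(OH)(cod)]2 (2.5 mol %), (R)-BINAP (6 mol %), dioxane/H2O (10:1), 50 °C
Reagents that add atoms: none
Why: In this rhodium-catalysed asymmetric conjugate addition (Hayashi–Miyaura reaction) the alkenyl group adds to the unsubstituted enone C9=C1 rather than the slower α-substituted C7=C6 enone, and (R)-BINAP, the antipode that turns cyclohex-2-enone into (R)-3-arylcyclohexanones, should select the corresponding face and set C1 as (S), as known for 1-substituted alkenylboron reagents and cyclohexadienone monoketals.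

Step 6
Reactants: 8 (5S)-4,4-dimethoxy-2-(TBS-oxymethyl)-5-[1-(trimethylsilyl)ethenyl]cyclohex-2-en-1-one
Product: 9 (5S)-5-(1-iodoethenyl)-4,4-dimethoxy-2-(TBS-oxymethyl)cyclohex-2-en-1-one
Conditions: N-iodosuccinimide, MeCN/ClCH2CN (4:1), 0 °C → rt, dark
Reagents that add atoms: N-iodosuccinimide, O=C1CCC(=O)N1I
Why: Iododesilylation (electrophilic ipso substitution) of the 1,1-disubstituted vinylsilane puts iodine on C2 while the electron-poor enone alkene, the ketal and the silyl ether stay inert, and at this stage no electron-rich alkene is yet present.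

Step 7
Reactants: 9 (5S)-5-(1-iodoethenyl)-4,4-dimethoxy-2-(TBS-oxymethyl)cyclohex-2-en-1-one
Product: 10 (1R,5S)-5-(1-iodoethenyl)-4,4-dimethoxy-2-(TBS-oxymethyl)cyclohex-2-en-1-ol
Conditions: NaBH4, CeCl3·7H2O, MeOH, −78 °C
Reagents that add atoms: none
Why: Luche reduction gives only 1,2-reduction, and axial hydride delivery to the half-chair that holds the C1 substituent pseudo-equatorial should place the C8 hydroxyl cis to the iodoethenyl group, as in the reduction of carvone to cis-carveol.

Step 8
Reactants: 10 (1R,5S)-5-(1-iodoethenyl)-4,4-dimethoxy-2-(TBS-oxymethyl)cyclohex-2-en-1-ol; 11 (S)-citronellic acid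
Product: 12 (1R,5S)-5-(1-iodoethenyl)-4,4-dimethoxy-2-(TBS-oxymethyl)cyclohex-2-en-1-yl (3S)-3,7-dimethyloct-6-enoate
Conditions: DCC, DMAP (cat.), CH2Cl2, 0 °C → rt
Reagents that add atoms: none
Why: Steglich esterification acylates the secondary allylic alcohol with retention at C8 under neutral conditions that spare the acid-labile ketal, and the ester also protects C8–O during the next steps.

Step 9
Reactants: 12 (1R,5S)-5-(1-iodoethenyl)-4,4-dimethoxy-2-(TBS-oxymethyl)cyclohex-2-en-1-yl (3S)-3,7-dimethyloct-6-enoate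
Product: 13 (1R,5S)-5-(1-iodoethenyl)-4-oxo-2-(TBS-oxymethyl)cyclohex-2-en-1-yl (3S)-3,7-dimethyloct-6-enoate
Conditions: oxalic acid (10 % aq.), SiO2, CH2Cl2, rt
Reagents that add atoms: water, O
Why: The allylic dimethyl ketal ionises easily, so mild acid-catalysed ketal hydrolysis on wet silica should free the C10 enone without cleaving the primary silyl ether or the allylic ester.

Step 10
Reactants: 13 (1R,5S)-5-(1-iodoethenyl)-4-oxo-2-(TBS-oxymethyl)cyclohex-2-en-1-yl (3S)-3,7-dimethyloct-6-enoate
Product: 14 (1R,4R,5S)-4-hydroxy-5-(1-iodoethenyl)-2-(TBS-oxymethyl)cyclohex-2-en-1-yl (3S)-3,7-dimethyloct-6-enoate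
Conditions: LiBH(s-Bu)3, THF, −78 °C; aq. NH4Cl
Reagents that add atoms: none
Why: The bulky hydride reduces the β,β-disubstituted enone in the 1,2 sense and attacks equatorially beside the pseudo-equatorial C1 substituent (or anti to it in the other half-chair), so the C10 hydroxyl should emerge cis to the iodoethenyl group (the cis-2-alkylcyclohexanol pattern), completing the all-cis C8, C10, C1 array.

Step 11
Reactants: 14 (1R,4R,5S)-4-hydroxy-5-(1-iodoethenyl)-2-(TBS-oxymethyl)cyclohex-2-en-1-yl (3S)-3,7-dimethyloct-6-enoate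
Product: 15 (1R,4R,5S)-4-(TBS-oxy)-5-(1-iodoethenyl)-2-(TBS-oxymethyl)cyclohex-2-en-1-yl (3S)-3,7-dimethyloct-6-enoate
Conditions: t-BuMe2SiOTf, 2,6-lutidine, CH2Cl2, −78 → 0 °C
Reagents that add atoms: tert-butyldimethylsilyl trifluoromethanesulfonate, CC(C)(C)[Si](C)(C)OS(=O)(=O)C(F)(F)F
Why: Silyl triflate with a hindered pyridine base silylates the hindered allylic alcohol at low temperature without acyl migration (silyl ether formation).

Step 12
Reactants: 15 (1R,4R,5S)-4-(TBS-oxy)-5-(1-iodoethenyl)-2-(TBS-oxymethyl)cyclohex-2-en-1-yl (3S)-3,7-dimethyloct-6-enoate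
Product: 18 Claisen acid: ring A with 1-iodoethenyl on C1; OTBS on C10; CH2OTBS on C7; C7=C8; C6 bonded to C5 that carries CO2H and the (S)-6-methylhept-5-en-2-yl chain, via silyl ketene acetal 16 (not isolated), via trimethylsilyl ester 17 (not isolated)
Conditions: LiN(i-Pr)2, THF/DMPU, −78 °C; Me3SiCl, Et3N; −78 → 60 °C; aq. citric acid
Reagents that add atoms: chlorotrimethylsilane, C[Si](C)(C)Cl (silyl group of 16 and 17 only)
Why: In this Ireland–Claisen rearrangement enolisation in THF/DMPU should give the Z silyl ketene acetal, the [3,3] shift transfers the C8 configuration suprafacially to C6 (C5 cis to the C10 and C1 substituents), and the boat-like transition state usual for cyclohexenyl esters, which here also keeps the silyloxy group clear of the cis C1 and C10 substituents, should turn the side chain away from C10 and so set C5.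

Step 13
Reactants: 18 Claisen acid
Product: 20 Weinreb amide (N-methoxy-N-methylamide of 18), via acid chloride 19 (not isolated)
Conditions: 1-chloro-N,N,2-trimethylprop-1-en-1-amine, CH2Cl2, 0 °C; then MeNH(OMe)·HCl, pyridine, 0 °C → rt
Reagents that add atoms: 1-chloro-N,N,2-trimethylprop-1-en-1-amine, CC(C)=C(Cl)N(C)C (chlorine of 19); N,O-dimethylhydroxylamine hydrochloride, CNOC.Cl
Why: Neutral acid chloride formation with the α-chloroenamine and acylation of N,O-dimethylhydroxylamine should convert the hindered acid into the Weinreb amide without acid exposure of the silyl ethers.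

Step 14
Reactants: 20 Weinreb amide
Product: 21 methyl ketone (cyclisation precursor): ring A with 1-iodoethenyl on C1; OTBS on C10; CH2OTBS on C7; C6 bonded to C5 that carries the C4 acetyl group and the side chain
Conditions: MeMgBr, THF, 0 °C; aq. NH4Cl
Reagents that add atoms: methylmagnesium bromide, C[Mg]Br
Why: In the Weinreb ketone synthesis the chelated tetrahedral adduct stops at mono-addition, and the Grignard reagent does not exchange with the vinyl iodide as an alkyllithium would.

Step 15
Reactants: 21 methyl ketone (cyclisation precursor)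
Product: 22 2-methylenebicyclo[4.3.1]dec-7-en-4-one with the C5 side chain; CH2OTBS on C7; OTBS on C10
Conditions: KN(SiMe3)2 (2.2 equiv), THF, −78 °C; Pd2(dba)3 (5 mol %), DPEphos (12 mol %), −78 → 45 °C; AcOH, −78 °C
Reagents that add atoms: none
Why: KN(SiMe3)2 removes a proton from the C3 methyl group kinetically at −78 °C, zerovalent palladium inserts into the C2–I bond, the enolate replaces iodide on the divalent palladium centre and reductive elimination forms C2–C3. The closest known reaction type is the palladium-catalysed intramolecular α-alkenylation of ketone enolates with vinyl halides, used to close bridged carbocycles and azabicycles that carry an exocyclic alkene, the bicyclo[4.3.1]decane ring size being known from the corresponding enolate arylation. The seven-membered ring C1–C2–C3–C4–C5–C6–C10 closes in the 7-exo mode, the alkene staying exocyclic, across the cis C1 and C6 arms of ring A, which must both turn axial. No stereocentre is created, and C1, C5, C6, C10 and C11 are carried through unchanged. The step needs coupling at C3 and not at C5 or at oxygen, and no epimerisation at C5: irreversible kinetic deprotonation of the methyl group by the hindered amide, the second equivalent of base that holds the product as its C3 dienolate, and the crowding and strain of the alternative five-membered closure at the fully substituted C5 should secure this. Protonation of the dienolate at C3 by acetic acid at −78 °C leaves the alkene out of conjugation.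

Step 16
Reactants: 22 bicyclic ketone
Product: 23 C4 alcohol: hydroxyl on the face of the seven-membered ring turned toward the C7=C8–C9 bridge; cis to the C5 side chain
Conditions: NaBH4, CeCl3·7H2O, MeOH/THF, −40 °C
Reagents that add atoms: none
Why: Hydride should attack the C4 ketone from the exo face, because the C7=C8–C9 bridge of ring A covers the other face, and the weakly basic Luche conditions at low temperature avoid migration of the exocyclic alkene into conjugation.

Step 17
Reactants: 23 C4 alcohol
Product: 24 C4 acetate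
Conditions: Ac2O, DMAP, pyridine, rt
Reagents that add atoms: acetic anhydride, CC(=O)OC(C)=O
Why: DMAP-catalysed acetylation of the only free hydroxyl installs the C4 acetate before the other two oxygens are unmasked.

Step 18
Reactants: 24 C4 acetate
Product: 25 C10,C12-diol
Conditions: HF·pyridine, pyridine, THF, 0 °C → rt
Reagents that add atoms: none
Why: Buffered fluoride desilylation removes both silyl ethers under non-basic conditions, so the acetate neither migrates nor hydrolyses and the alkenes are untouched.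

Step 19
Reactants: 25 C10,C12-diol
Product: 26 enal: C7 carbaldehyde with free C10 hydroxyl
Conditions: MnO2, CH2Cl2, rt
Reagents that add atoms: none
Why: MnO2 oxidises only the allylic primary alcohol at C12 to the conjugated aldehyde, the C10 alcohol being neither allylic nor close enough to the aldehyde to form a lactol.

Step 20
Reactants: 26 enal
Product: 27 target diacetate CNP0197379.1
Conditions: Ac2O, DMAP, pyridine, CH2Cl2, rt
Reagents that add atoms: acetic anhydride, CC(=O)OC(C)=O
Why: DMAP-catalysed acetylation of the remaining C10 hydroxyl completes the target.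

**Compound list**

1 | 2-hydroxy-5-methoxybenzaldehyde | COc1ccc(O)c(C=O)c1 | starting material
2 | 2-(hydroxymethyl)-4-methoxyphenol | COc1ccc(O)c(CO)c1 | intermediate
3 | 2-(TBS-oxymethyl)-4-methoxyphenol | COc1ccc(O)c(CO[Si](C)(C)C(C)(C)C)c1 | intermediate
4 | 2-(TBS-oxymethyl)-4,4-dimethoxycyclohexa-2,5-dien-1-one | O=C1C=CC(OC)(OC)C=C1CO[Si](C)(C)C(C)(C)C | intermediate
5 | (1-bromoethenyl)trimethylsilane | C=C(Br)[Si](C)(C)C | starting material
6 | [1-(trimethylsilyl)ethenyl]magnesium bromide | C=C([Si](C)(C)C)[Mg]Br | intermediate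
7 | 4,4,5,5-tetramethyl-2-[1-(trimethylsilyl)ethenyl]-1,3,2-dioxaborolane | C=C([Si](C)(C)C)B1OC(C)(C)C(C)(C)O1 | intermediate
8 | (5S)-4,4-dimethoxy-2-(TBS-oxymethyl)-5-[1-(trimethylsilyl)ethenyl]cyclohex-2-en-1-one | O=C1C[C@H](C(=C)[Si](C)(C)C)C(OC)(OC)C=C1CO[Si](C)(C)C(C)(C)C | intermediate
9 | (5S)-5-(1-iodoethenyl)-4,4-dimethoxy-2-(TBS-oxymethyl)cyclohex-2-en-1-one | O=C1C[C@H](C(I)=C)C(OC)(OC)C=C1CO[Si](C)(C)C(C)(C)C | intermediate
10 | (1R,5S)-5-(1-iodoethenyl)-4,4-dimethoxy-2-(TBS-oxymethyl)cyclohex-2-en-1-ol (hydroxyl cis to iodoethenyl) | O[C@@H]1C[C@H](C(I)=C)C(OC)(OC)C=C1CO[Si](C)(C)C(C)(C)C | intermediate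
11 | (S)-citronellic acid, (3S)-3,7-dimethyloct-6-enoic acid | OC(=O)C[C@@H](C)CCC=C(C)C | starting material
12 | (1R,5S)-5-(1-iodoethenyl)-4,4-dimethoxy-2-(TBS-oxymethyl)cyclohex-2-en-1-yl (3S)-3,7-dimethyloct-6-enoate | O=C(C[C@@H](C)CCC=C(C)C)O[C@@H]1C[C@H](C(I)=C)C(OC)(OC)C=C1CO[Si](C)(C)C(C)(C)C | intermediate
13 | (1R,5S)-5-(1-iodoethenyl)-4-oxo-2-(TBS-oxymethyl)cyclohex-2-en-1-yl (3S)-3,7-dimethyloct-6-enoate | O=C(C[C@@H](C)CCC=C(C)C)O[C@@H]1C[C@H](C(I)=C)C(=O)C=C1CO[Si](C)(C)C(C)(C)C | intermediate
14 | (1R,4R,5S)-4-hydroxy-5-(1-iodoethenyl)-2-(TBS-oxymethyl)cyclohex-2-en-1-yl (3S)-3,7-dimethyloct-6-enoate (all-cis) | O=C(C[C@@H](C)CCC=C(C)C)O[C@@H]1C[C@H](C(I)=C)[C@H](O)C=C1CO[Si](C)(C)C(C)(C)C | intermediate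
15 | (1R,4R,5S)-4-(TBS-oxy)-5-(1-iodoethenyl)-2-(TBS-oxymethyl)cyclohex-2-en-1-yl (3S)-3,7-dimethyloct-6-enoate (all-cis) | O=C(C[C@@H](C)CCC=C(C)C)O[C@@H]1C[C@H](C(I)=C)[C@H](O[Si](C)(C)C(C)(C)C)C=C1CO[Si](C)(C)C(C)(C)C | intermediate
16 | Z trimethylsilyl ketene acetal of 15 (side chain cis to OSiMe3) | C[Si](C)(C)O/C(=C\[C@@H](C)CCC=C(C)C)O[C@@H]1C[C@H](C(I)=C)[C@H](O[Si](C)(C)C(C)(C)C)C=C1CO[Si](C)(C)C(C)(C)C | intermediate
17 | trimethylsilyl ester of acid 18 | C=C(I)[C@H]1CC=C(CO[Si](C)(C)C(C)(C)C)[C@@H]([C@H](C(=O)O[Si](C)(C)C)[C@@H](C)CCC=C(C)C)[C@H]1O[Si](C)(C)C(C)(C)C | intermediate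
18 | Claisen acid: ring A with 1-iodoethenyl (C1), OTBS (C10), CH2OTBS (C7), C7=C8, and on C6 the C5 carbon bearing CO2H and the (S)-6-methylhept-5-en-2-yl chain, C1/C10/C6 substituents all cis | C=C(I)[C@H]1CC=C(CO[Si](C)(C)C(C)(C)C)[C@@H]([C@H](C(=O)O)[C@@H](C)CCC=C(C)C)[C@H]1O[Si](C)(C)C(C)(C)C | intermediate
19 | acid chloride of 18 | C=C(I)[C@H]1CC=C(CO[Si](C)(C)C(C)(C)C)[C@@H]([C@H](C(=O)Cl)[C@@H](C)CCC=C(C)C)[C@H]1O[Si](C)(C)C(C)(C)C | intermediate
20 | N-methoxy-N-methylamide (Weinreb amide) of 18 | C=C(I)[C@H]1CC=C(CO[Si](C)(C)C(C)(C)C)[C@@H]([C@H](C(=O)N(C)OC)[C@@H](C)CCC=C(C)C)[C@H]1O[Si](C)(C)C(C)(C)C | intermediate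
21 | methyl ketone, cyclisation precursor: as 18 with C4 acetyl in place of CO2H | C=C(I)[C@H]1CC=C(CO[Si](C)(C)C(C)(C)C)[C@@H]([C@H](C(C)=O)[C@@H](C)CCC=C(C)C)[C@H]1O[Si](C)(C)C(C)(C)C | intermediate
22 | 2-methylenebicyclo[4.3.1]dec-7-en-4-one with C5 (S)-6-methylhept-5-en-2-yl chain, C7 CH2OTBS and C10 OTBS (C10–O cis on ring A to the C1–C2 and C6–C5 bonds) | C=C1CC(=O)[C@H]([C@@H](C)CCC=C(C)C)[C@@H]2C(CO[Si](C)(C)C(C)(C)C)=CC[C@H]1[C@@H]2O[Si](C)(C)C(C)(C)C | intermediate
23 | C4 alcohol of 22 (hydroxyl cis to the C5 side chain, on the face toward the C7=C8–C9 bridge) | C=C1C[C@H](O)[C@H]([C@@H](C)CCC=C(C)C)[C@@H]2C(CO[Si](C)(C)C(C)(C)C)=CC[C@H]1[C@@H]2O[Si](C)(C)C(C)(C)C | intermediate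
24 | C4 acetate of 23 | C=C1C[C@H](OC(C)=O)[C@H]([C@@H](C)CCC=C(C)C)[C@@H]2C(CO[Si](C)(C)C(C)(C)C)=CC[C@H]1[C@@H]2O[Si](C)(C)C(C)(C)C | intermediate
25 | C4 acetate with free C10 and C12 hydroxyls | C=C1C[C@H](OC(C)=O)[C@H]([C@@H](C)CCC=C(C)C)[C@@H]2C(CO)=CC[C@H]1[C@@H]2O | intermediate
26 | C4 acetate, C7 carbaldehyde, free C10 hydroxyl | C=C1C[C@H](OC(C)=O)[C@H]([C@@H](C)CCC=C(C)C)[C@@H]2C(C=O)=CC[C@H]1[C@@H]2O | intermediate
27 | CNP0197379.1: 7-formyl-2-methylene-5-[(2S)-6-methylhept-5-en-2-yl]bicyclo[4.3.1]dec-7-ene-4,10-diyl diacetate | C=C1C[C@H](OC(C)=O)[C@H]([C@@H](C)CCC=C(C)C)[C@@H]2C(C=O)=CC[C@H]1[C@@H]2OC(C)=O | target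

**Step count and risks**

Total steps: 20. Longest linear sequence: 19 steps (steps 1–3 and 5–20, from 1); step 4 is a one-step side branch.

Steps most likely to fail:

Step 15 (key step). After oxidative addition the seven-membered ring closure may be slow, so that loss of hydrogen iodide, reduction of the C–I bond, bonding through the enolate oxygen or proton exchange that scrambles C5 take over. The fallback sets out from 20 and returns at 22, closing the ring at C3–C4 instead. Stille coupling of 20 with (tributylstannyl)methanol (Pd(PPh3)4, dioxane, 90 °C) would give the 2-substituted allylic alcohol F1. An Appel reaction (CBr4, PPh3) would give the allylic bromide F2, and i-Bu2AlH at −78 °C the aldehyde F3. CrCl2 in THF at high dilution would then generate the allylchromium species, which adds to the C4 aldehyde through its far terminus (intramolecular Nozaki–Hiyama allylation). This closes the seven-membered ring with the exo-methylene already on C2 and gives the homoallylic alcohol F4 (either C4 epimer). Dess–Martin oxidation of F4 gives 22.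

Step 12. The [3,3] shift must deliver C5 to the face of ring A that already carries the C1 and C10 substituents. It may therefore be slow enough for the amide base to eliminate hydrogen iodide from the vinyl iodide, or for chair and boat pathways to compete and erode the C5 configuration. The fallback sets out from 15 and returns at 21 by a decarboxylative Carroll rearrangement. C-Acetylation of the ester enolate of 15 (LiN(SiMe3)2, THF, −78 °C; N-acetylimidazole) would give the β-keto ester F5. On heating in xylene F5 should rearrange through its enol and lose CO2 to give 21 directly, bypassing steps 13 and 14. C5 is then fixed by ketonisation, and the C5 epimers would be separated at 21.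

Step 5. Transmetalation of the hindered α-silyl alkenylboronate may be slow, so that protodeboronation outruns addition, or the facial selectivity may be incomplete. The fallback sets out from 4 and returns at 10 by racemic addition and enzymatic resolution. The Grignard reagent 6 with CuBr·SMe2 and Me3SiCl in THF at −78 °C would add to 4 to give 8 together with its enantiomer F6. Steps 6 and 7 on the racemate would give 9 with its enantiomer F7 and 10 with its enantiomer F8. Lipase-catalysed acylation (Burkholderia cepacia lipase, vinyl acetate, t-BuOMe) should acetylate the (1R)-alcohol to the acetate F9. F9 is separated from unreacted F8 and methanolysed (K2CO3, MeOH) to 10.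

**Further compounds**

F1 | step 15 | Weinreb amide 20 with 3-hydroxyprop-1-en-2-yl in place of 1-iodoethenyl on C1 | C=C(CO)[C@H]1CC=C(CO[Si](C)(C)C(C)(C)C)[C@@H]([C@H](C(=O)N(C)OC)[C@@H](C)CCC=C(C)C)[C@H]1O[Si](C)(C)C(C)(C)C
F2 | step 15 | allylic bromide from F1 (3-bromoprop-1-en-2-yl on C1) | C=C(CBr)[C@H]1CC=C(CO[Si](C)(C)C(C)(C)C)[C@@H]([C@H](C(=O)N(C)OC)[C@@H](C)CCC=C(C)C)[C@H]1O[Si](C)(C)C(C)(C)C
F3 | step 15 | C4 aldehyde from F2 | C=C(CBr)[C@H]1CC=C(CO[Si](C)(C)C(C)(C)C)[C@@H]([C@H](C=O)[C@@H](C)CCC=C(C)C)[C@H]1O[Si](C)(C)C(C)(C)C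
F4 | step 15 | bicyclic homoallylic C4 alcohol, C4 configuration not controlled | C=C1CC(O)[C@H]([C@@H](C)CCC=C(C)C)[C@@H]2C(CO[Si](C)(C)C(C)(C)C)=CC[C@H]1[C@@H]2O[Si](C)(C)C(C)(C)C
F5 | step 12 | β-keto ester: 2-acetyl derivative of ester 15 | O=C(C(C(C)=O)[C@@H](C)CCC=C(C)C)O[C@@H]1C[C@H](C(I)=C)[C@H](O[Si](C)(C)C(C)(C)C)C=C1CO[Si](C)(C)C(C)(C)C
F6 | step 5 | enantiomer of 8, (5R) | O=C1C[C@@H](C(=C)[Si](C)(C)C)C(OC)(OC)C=C1CO[Si](C)(C)C(C)(C)C
F7 | step 5 | enantiomer of 9, (5R) | O=C1C[C@@H](C(I)=C)C(OC)(OC)C=C1CO[Si](C)(C)C(C)(C)C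
F8 | step 5 | enantiomer of 10, (1S,5R) | O[C@H]1C[C@@H](C(I)=C)C(OC)(OC)C=C1CO[Si](C)(C)C(C)(C)C
F9 | step 5 | acetate of 10 | CC(=O)O[C@@H]1C[C@H](C(I)=C)C(OC)(OC)C=C1CO[Si](C)(C)C(C)(C)C
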